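**Plan**
The target is an achiral 2,5-dimethoxy-1,4-benzoquinone with indole A (2-(2-methylbut-3-en-2-yl)indol-3-yl) at C3 and indole B (indol-3-yl) at C6; it has no stereocentre, so no stereocontrol is needed.
Cuts, in retrosynthetic order: quinone to its bis-MOM hydroquinone; N1–C2 and C3–C3a of indole B (alkyne annulation with 2-iodoaniline); the aryl–alkyne bond, then the aryl C–I bond; the bond from the central ring to C3 of indole A; C2–C3 of indole A.
Enabling feature: indole B is bound to the central ring through C3 and carries hydrogen at C2 and N1, so its pyrrole ring (N1, C2, C3, C3a, C7a) can be closed onto an aryl alkyne whose other terminus bears a silyl group that is removed later.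
Forward order: pyrrole ring of indole A (step 2); attachment to the preformed six-membered quinone ring (step 3); chloride-to-methoxide exchange and masking as the hydroquinone bis-MOM ether (steps 4 and 5); iodination and alkynylation (steps 6 and 7); pyrrole ring of indole B (step 8); unmasking and oxidation (step 9).

Key step: step 8

Remark: compounds 1, 2, 6, 13 and 15 are taken as commercial, and both indole N–H groups are carried unprotected, with extra base where an N–H consumes it.

**Route**

Step 1
Reactants: 1 2,2-dimethylbut-3-enoic acid; 2 o-toluidine (2-methylaniline)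
Product: 4 2,2-dimethyl-N-(2-methylphenyl)but-3-enamide, via 2,2-dimethylbut-3-enoyl chloride 3 (not isolated)
Conditions: (COCl)2, cat. DMF, CH2Cl2, 0 °C to rt; then 2, Et3N, CH2Cl2, 0 °C to rt
Reagents that add atoms: none
Why: Schotten–Baumann-type acylation of the aniline by the acid chloride made in the flask should be clean, since the acid has no α-hydrogen and so no ketene pathway.

Step 2
Reactants: 4 2,2-dimethyl-N-(2-methylphenyl)but-3-enamide
Product: 5 2-(2-methylbut-3-en-2-yl)-1H-indole (indole A)
Conditions: n-BuLi (3 equiv), THF, −20 °C to rt; aq. NH4Cl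
Reagents that add atoms: none
Why: Madelung indole synthesis in its organolithium variant, in which the N,benzylic dianion of the o-toluidide cyclises onto the amide carbonyl and aromatises by loss of the oxygen, should suit a pivalamide-type amide that has no enolisable hydrogen.

Step 3
Reactants: 5 2-(2-methylbut-3-en-2-yl)-1H-indole; 6 2,5-dichloro-1,4-benzoquinone
Product: 8 2,5-dichloro-3-[2-(2-methylbut-3-en-2-yl)-1H-indol-3-yl]-1,4-benzoquinone, via dichlorohydroquinone adduct 7 (not isolated)
Conditions: conc. HCl (cat.), THF, rt; then DDQ, rt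
Reagents that add atoms: none
Why: Acid-promoted Michael-type (Friedel–Crafts) addition of the nucleophilic indole C3 to an unsubstituted carbon of the protonated haloquinone, followed by dehydrogenation of the hydroquinone adduct, is an established way to attach hindered 2-alkylindoles to this quinone.

Step 4
Reactants: 8 2,5-dichloro-3-[2-(2-methylbut-3-en-2-yl)-1H-indol-3-yl]-1,4-benzoquinone
Product: 9 2,5-dimethoxy-3-[2-(2-methylbut-3-en-2-yl)-1H-indol-3-yl]-1,4-benzoquinone
Conditions: NaOMe (3 equiv), MeOH/THF, 0 °C to 40 °C; AcOH quench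
Reagents that add atoms: sodium methoxide, [Na+].[O-]C
Why: Each chlorine sits on the β-carbon of a vinylogous acid chloride, so methoxide should replace it by addition–elimination (nucleophilic vinylic substitution), the usual behaviour of haloquinones.

Step 5
Reactants: 9 2,5-dimethoxy-3-[2-(2-methylbut-3-en-2-yl)-1H-indol-3-yl]-1,4-benzoquinone
Product: 11 3-[2,5-dimethoxy-3,6-bis(methoxymethoxy)phenyl]-2-(2-methylbut-3-en-2-yl)-1H-indole, via dimethoxyhydroquinone 10 (not isolated)
Conditions: Na2S2O4, THF/H2O, rt; then MOMCl, iPr2NEt, cat. Bu4NI, CH2Cl2, 0 °C to 40 °C, under argon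
Reagents that add atoms: chloromethyl methyl ether (MOMCl), COCCl
Why: Dithionite reduction of the quinone followed by Williamson-type O-alkylation of the two phenols under amine base should leave the far less acidic indole N–H untouched.

Step 6
Reactants: 11 3-[2,5-dimethoxy-3,6-bis(methoxymethoxy)phenyl]-2-(2-methylbut-3-en-2-yl)-1H-indole
Product: 12 3-[4-iodo-2,5-dimethoxy-3,6-bis(methoxymethoxy)phenyl]-2-(2-methylbut-3-en-2-yl)-1H-indole
Conditions: n-BuLi (2.4 equiv), TMEDA, THF, −78 to −20 °C; then 1,2-diiodoethane, −78 °C to rt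
Reagents that add atoms: 1,2-diiodoethane, ICCI
Why: Directed ortho-metalation should work because, after the first equivalent of base removes the indole N–H, the only hydrogen on the central ring lies between an OMOM and an OMe group, and the aryllithium is then iodinated by 1,2-diiodoethane, a mild iodine donor that should spare the N-lithioindole.

Step 7
Reactants: 12 3-[4-iodo-2,5-dimethoxy-3,6-bis(methoxymethoxy)phenyl]-2-(2-methylbut-3-en-2-yl)-1H-indole; 13 trimethylsilylacetylene
Product: 14 3-{2,5-dimethoxy-3,6-bis(methoxymethoxy)-4-[(trimethylsilyl)ethynyl]phenyl}-2-(2-methylbut-3-en-2-yl)-1H-indole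
Conditions: PdCl2(PPh3)2 (5 mol %), CuI (10 mol %), Et3N/THF, 65 °C, sealed tube
Reagents that add atoms: none
Why: Sonogashira coupling of an aryl iodide with a terminal alkyne should proceed on warming even with two ortho-alkoxy groups, and the silyl group caps the other alkyne terminus.

Step 8
Reactants: 14 3-{2,5-dimethoxy-3,6-bis(methoxymethoxy)-4-[(trimethylsilyl)ethynyl]phenyl}-2-(2-methylbut-3-en-2-yl)-1H-indole; 15 2-iodoaniline
Product: 16 3-{2,5-dimethoxy-3,6-bis(methoxymethoxy)-4-[2-(trimethylsilyl)-1H-indol-3-yl]phenyl}-2-(2-methylbut-3-en-2-yl)-1H-indole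
Conditions: Pd(OAc)2 (10 mol %), LiCl (1 equiv), Na2CO3 (3 equiv), DMF, 100 °C
Reagents that add atoms: none
Why: Zerovalent palladium generated from Pd(OAc)2 inserts into the C–I bond of 15, the arylpalladium species adds syn across the alkyne of 14 so that the aniline carbon bonds to the alkyne carbon bearing the central ring (future C3) while palladium takes the silylated carbon (future C2), and the aniline nitrogen then binds palladium and C–N reductive elimination releases the indole. The closest known reaction is the Larock heteroannulation of 2-iodoaniline with aryl(trialkylsilyl)alkynes, which gives 3-aryl-2-silylindoles. The pyrrole ring of indole B closes in a [3+2] sense: C3–C3a forms first by intermolecular carbopalladation, then the five-membered ring closes by N1–C2 reductive elimination from a six-membered azapalladacycle. No stereocentre is formed. The step needs regioselective insertion, which the trimethylsilyl group should secure because the bulky, metal-stabilising silyl carbon prefers the position on the long C–Pd bond. It also needs preference for the alkyne over the vinyl group of indole A, which stronger alkyne coordination and the neopentyl-type hindrance of that vinyl group should provide, while chloride and the mild carbonate base keep the alkynyl C–Si bond intact until insertion.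

Step 9
Reactants: 16 3-{2,5-dimethoxy-3,6-bis(methoxymethoxy)-4-[2-(trimethylsilyl)-1H-indol-3-yl]phenyl}-2-(2-methylbut-3-en-2-yl)-1H-indole
Product: 18 2,5-dimethoxy-3-(1H-indol-3-yl)-6-[2-(2-methylbut-3-en-2-yl)-1H-indol-3-yl]-1,4-benzoquinone, via bis(indolyl)hydroquinone 17 (not isolated)
Conditions: HCl (3 M), MeOH, 45 °C; then Ag2O, CH2Cl2, rt
Reagents that add atoms: none
Why: Acid methanolysis should cleave both MOM acetals and remove the C2 silyl group by ipso-protodesilylation of the electron-rich indole, after which the electron-rich hydroquinone is dehydrogenated to the para-quinone by Ag2O under neutral conditions.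

**Compound list**
1 | 2,2-dimethylbut-3-enoic acid | C=CC(C)(C)C(=O)O | starting material
2 | o-toluidine (2-methylaniline) | Cc1ccccc1N | starting material
3 | 2,2-dimethylbut-3-enoyl chloride | C=CC(C)(C)C(=O)Cl | intermediate
4 | 2,2-dimethyl-N-(2-methylphenyl)but-3-enamide | C=CC(C)(C)C(=O)Nc1ccccc1C | intermediate
5 | 2-(2-methylbut-3-en-2-yl)-1H-indole (indole A) | C=CC(C)(C)c1cc2ccccc2[nH]1 | intermediate
6 | 2,5-dichloro-1,4-benzoquinone | O=C1C=C(Cl)C(=O)C=C1Cl | starting material
7 | 2,5-dichloro-3-[2-(2-methylbut-3-en-2-yl)-1H-indol-3-yl]benzene-1,4-diol | C=CC(C)(C)c1[nH]c2ccccc2c1-c1c(O)c(Cl)cc(O)c1Cl | intermediate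
8 | 2,5-dichloro-3-[2-(2-methylbut-3-en-2-yl)-1H-indol-3-yl]-1,4-benzoquinone | C=CC(C)(C)c1[nH]c2ccccc2c1C1=C(Cl)C(=O)C=C(Cl)C1=O | intermediate
9 | 2,5-dimethoxy-3-[2-(2-methylbut-3-en-2-yl)-1H-indol-3-yl]-1,4-benzoquinone | C=CC(C)(C)c1[nH]c2ccccc2c1C1=C(OC)C(=O)C=C(OC)C1=O | intermediate
10 | 2,5-dimethoxy-3-[2-(2-methylbut-3-en-2-yl)-1H-indol-3-yl]benzene-1,4-diol | C=CC(C)(C)c1[nH]c2ccccc2c1-c1c(O)c(OC)cc(O)c1OC | intermediate
11 | 3-[2,5-dimethoxy-3,6-bis(methoxymethoxy)phenyl]-2-(2-methylbut-3-en-2-yl)-1H-indole | C=CC(C)(C)c1[nH]c2ccccc2c1-c1c(OCOC)c(OC)cc(OCOC)c1OC | intermediate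
12 | 3-[4-iodo-2,5-dimethoxy-3,6-bis(methoxymethoxy)phenyl]-2-(2-methylbut-3-en-2-yl)-1H-indole | C=CC(C)(C)c1[nH]c2ccccc2c1-c1c(OCOC)c(OC)c(I)c(OCOC)c1OC | intermediate
13 | trimethylsilylacetylene (ethynyltrimethylsilane) | C#C[Si](C)(C)C | starting material
14 | 3-{2,5-dimethoxy-3,6-bis(methoxymethoxy)-4-[(trimethylsilyl)ethynyl]phenyl}-2-(2-methylbut-3-en-2-yl)-1H-indole | C=CC(C)(C)c1[nH]c2ccccc2c1-c1c(OCOC)c(OC)c(C#C[Si](C)(C)C)c(OCOC)c1OC | intermediate
15 | 2-iodoaniline | Nc1ccccc1I | starting material
16 | 3-{2,5-dimethoxy-3,6-bis(methoxymethoxy)-4-[2-(trimethylsilyl)-1H-indol-3-yl]phenyl}-2-(2-methylbut-3-en-2-yl)-1H-indole | C=CC(C)(C)c1[nH]c2ccccc2c1-c1c(OCOC)c(OC)c(-c2c([Si](C)(C)C)[nH]c3ccccc23)c(OCOC)c1OC | intermediate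
17 | 2,5-dimethoxy-3-(1H-indol-3-yl)-6-[2-(2-methylbut-3-en-2-yl)-1H-indol-3-yl]benzene-1,4-diol | C=CC(C)(C)c1[nH]c2ccccc2c1-c1c(O)c(OC)c(-c2c[nH]c3ccccc23)c(O)c1OC | intermediate
18 | 2,5-dimethoxy-3-(1H-indol-3-yl)-6-[2-(2-methylbut-3-en-2-yl)-1H-indol-3-yl]-1,4-benzoquinone | C=CC(C)(C)c1[nH]c2ccccc2c1C1=C(OC)C(=O)C(c2c[nH]c3ccccc23)=C(OC)C1=O | target

**Step count**
Total: 9 steps. Longest linear sequence: 9 steps (1 to 18); compounds 2, 6, 13 and 15 enter as commercial partners.

**Steps most likely to fail**

Step 8. Carbopalladation of an alkyne flanked by a silyl group and a doubly ortho-substituted aryl ring may be slow. That would let Heck arylation of the vinyl group of indole A, base-induced loss of silicon from the alkyne before insertion, or insertion with the opposite regiochemistry compete. The fallback makes the bond from the central ring to C3 of indole B by cross-coupling instead. It sets out from 12: Suzuki–Miyaura coupling with commercial tert-butyl 3-(4,4,5,5-tetramethyl-1,3,2-dioxaborolan-2-yl)-1H-indole-1-carboxylate (Pd(OAc)2, SPhos, K3PO4, toluene/H2O, 90 °C) should give tert-butyl 3-{2,5-dimethoxy-3,6-bis(methoxymethoxy)-4-[2-(2-methylbut-3-en-2-yl)-1H-indol-3-yl]phenyl}-1H-indole-1-carboxylate F1. HCl in MeOH should then remove the carbamate and both MOM groups, and the route is rejoined at 17, which is oxidised to 18 as in step 9.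

Step 6. Metalation of the N-lithiated substrate may be incomplete, or the iodine donor may also attack the metalated indole at C3 (haloindolenine formation), so that the aryl iodide is formed unselectively. The fallback avoids any halogen electrophile and builds the alkyne carbon by carbon. It sets out from 11: the same metalation quenched with DMF should give 2,5-dimethoxy-3,6-bis(methoxymethoxy)-4-[2-(2-methylbut-3-en-2-yl)-1H-indol-3-yl]benzaldehyde F2. Ohira–Bestmann homologation (dimethyl (1-diazo-2-oxopropyl)phosphonate, K2CO3, MeOH, rt) should give 3-[4-ethynyl-2,5-dimethoxy-3,6-bis(methoxymethoxy)phenyl]-2-(2-methylbut-3-en-2-yl)-1H-indole F3. Double deprotonation with LiN(SiMe3)2 (2.2 equiv) and silylation with TMSCl, with the N–Si bond hydrolysed on aqueous NaHCO3 work-up, brings the route back at 14, bypassing 12 and step 7.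

Step 4. Methoxide may add to the unsubstituted quinone carbon instead of displacing chloride, exchange of the hindered chloride next to indole A may stall, or the vinylogous esters may hydrolyse during work-up. The fallback separates substitution from methylation. It sets out from 8: NaOH in aqueous MeOH at reflux, then acidification, should give 2,5-dihydroxy-3-[2-(2-methylbut-3-en-2-yl)-1H-indol-3-yl]-1,4-benzoquinone F4. O-methylation of the two vinylogous acid hydroxyls with Me2SO4 and K2CO3 in acetone, conditions too mild to alkylate the indole nitrogen, comes back to the route at 9.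

**Further compounds**
F1 | step 8 | tert-butyl 3-{2,5-dimethoxy-3,6-bis(methoxymethoxy)-4-[2-(2-methylbut-3-en-2-yl)-1H-indol-3-yl]phenyl}-1H-indole-1-carboxylate | C=CC(C)(C)c1[nH]c2ccccc2c1-c1c(OCOC)c(OC)c(-c2cn(C(=O)OC(C)(C)C)c3ccccc23)c(OCOC)c1OC
F2 | step 6 | 2,5-dimethoxy-3,6-bis(methoxymethoxy)-4-[2-(2-methylbut-3-en-2-yl)-1H-indol-3-yl]benzaldehyde | C=CC(C)(C)c1[nH]c2ccccc2c1-c1c(OCOC)c(OC)c(C=O)c(OCOC)c1OC
F3 | step 6 | 3-[4-ethynyl-2,5-dimethoxy-3,6-bis(methoxymethoxy)phenyl]-2-(2-methylbut-3-en-2-yl)-1H-indole | C=CC(C)(C)c1[nH]c2ccccc2c1-c1c(OCOC)c(OC)c(C#C)c(OCOC)c1OC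
F4 | step 4 | 2,5-dihydroxy-3-[2-(2-methylbut-3-en-2-yl)-1H-indol-3-yl]-1,4-benzoquinone | C=CC(C)(C)c1[nH]c2ccccc2c1C1=C(O)C(=O)C=C(O)C1=O
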